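**Retrosynthetic overview**
1. Endgame: the 6‑oxo‑7(19)‑ene comes from a C6/C7 diol (oxidation, then dehydration). The two esters are put on late, and the oxepane is closed by C3–OH displacing a C16 triflate.
2. Key step: an intramolecular Diels–Alder reaction of a C9‑dienyl / C2‑enone oxonane builds the tetrahydrofuran and cyclohexene together (C1, C10, C14). C11, C12 and C15 then follow by substrate‑controlled hydroboration.
3. Oxonane: ring‑closing metathesis (C6=C7) of a bis‑alkenyl ether. The C2–O–C9 ether stereocentre C9 is set by alkylating a 1,4‑dioxan‑2‑one enolate templated by C2/C3.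
4. C2–C3–C4 triad: from L‑serine‑derived (S)‑glycerate acetonide (C2) by two chelation‑controlled additions (vinyl to the methyl ketone, allyl to the α‑hydroxy aldehyde).
5. Ring order: oxonane (RCM) → tetrahydrofuran + cyclohexene (IMDA) → oxepane (etherification).

Assumption: asbestinin numbering is used (ether oxygens C2–O–C9 and C3–O–C16); the target is (1S,2S,3S,4R,9S,10R,11R,12R,14S,15R). The C6/C7 diol configuration in 13, 14 and 19–28 (C7 only in 29) is left undefined because both carbons end up sp².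

**Step 1**
Reactants: 1, methyl (4S)-2,2-dimethyl-1,3-dioxolane-4-carboxylate
Product: 2, 1-[(4S)-2,2-dimethyl-1,3-dioxolan-4-yl]ethanone
Conditions: MeNH(OMe)·HCl, i‑PrMgCl, THF, −20 °C; then MeMgBr, −20→0 °C (one pot)
Reagents that add atoms: methylmagnesium bromide, C[Mg]Br
Why: In situ Weinreb amide formation and Grignard acylation stop at the ketone via the stable chelate; the bought stereocentre (C2) is untouched at low temperature.

**Step 2**
Reactants: 2
Product: 3, (2S)-2-[(4S)-2,2-dimethyl-1,3-dioxolan-4-yl]but-3-en-2-ol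
Conditions: CH2=CHMgBr, THF, −78 °C
Reagents that add atoms: vinylmagnesium bromide, C=C[Mg]Br
Why: Cram‑chelate Grignard addition (Mg bridges C=O and the α‑dioxolane oxygen); vinyl enters anti to the ring CH2 and sets C3 threo to C2–O (expect about 8:1, minor isomer removed by chromatography).

**Step 3**
Reactants: 3
Product: 4, (2S,3R)-2-[(4S)-2,2-dimethyl-1,3-dioxolan-4-yl]hex-5-ene-2,3-diol
Conditions: O3, CH2Cl2/MeOH, −78 °C; Me2S; then In, allyl bromide, THF/H2O, rt (α‑hydroxy aldehyde not isolated)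
Reagents that add atoms: ozone, [O-][O+]=O; allyl bromide, C=CCBr
Why: Ozonolysis followed by indium Barbier allylation; the free tertiary α‑OH chelates indium and allyl attacks from the methyl side (anti to the dioxolanyl group), setting C4 (R), threo to C3–O.

**Step 4**
Reactants: 4
Product: 5, 3‑O‑(4‑methoxybenzyl) ether of 4 (C4–OPMB, tertiary C3–OH free)
Conditions: NaH (1.05 equiv), PMBCl, TBAI, DMF, 0 °C
Reagents that add atoms: 4‑methoxybenzyl chloride, COc1ccc(CCl)cc1
Why: Williamson etherification; the secondary alkoxide reacts far faster than the tertiary one.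

**Step 5**
Reactants: 5
Product: 6, (2S,3R,4R)-4-(4-methoxybenzyloxy)-3-methylhept-6-ene-1,2,3-triol
Conditions: AcOH/H2O (4:1), 40 °C
Reagents that add atoms: none
Why: Acid hydrolysis of the terminal acetonide; PMB ether and alkene are stable.

**Step 6**
Reactants: 6
Product: 7, 1‑O‑triisopropylsilyl ether of 6 (C2–OH and C3–OH free)
Conditions: TIPSCl, imidazole, DMF, 0 °C
Reagents that add atoms: triisopropylsilyl chloride, CC(C)[Si](Cl)(C(C)C)C(C)C
Why: Primary‑selective silylation; TIPS is chosen because it resists 1,2 O→O silyl migration in the next basic step.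

**Step 7**
Reactants: 7
Product: 8, 2‑O‑(carboxymethyl) ether of 7 (glycolic acid ether at C2–O)
Conditions: NaH (3.5 equiv), BrCH2CO2H, THF, 0 °C→rt
Reagents that add atoms: bromoacetic acid, OC(=O)CBr
Why: Williamson O‑alkylation with sodium bromoacetate; the secondary C2 alkoxide reacts, the tertiary C3 alkoxide does not.

**Step 8**
Reactants: 8
Product: 9, 1,4‑dioxan‑2‑one (ring O4–C2–C3–O1–C(=O)–CH2) carrying CH2OTIPS on C2 and Me plus the CH(OPMB)CH2CH=CH2 chain on C3
Conditions: 2,4,6‑Cl3C6H2COCl, Et3N, THF; then DMAP, PhMe, 60 °C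
Reagents that add atoms: none
Why: Yamaguchi lactonization onto the tertiary C3–OH closes a six‑membered lactone that serves as the stereocontrolling template.

**Step 9**
Reactants: 9
Product: 10, 3‑(2‑methylallyl) derivative of 9 with the new C9 centre trans to the C2 CH2OTIPS group (9S)
Conditions: LDA, THF, −78 °C; CH2=C(Me)CH2Br, DMPU, −78→−45 °C; AcOH quench
Reagents that add atoms: 3‑bromo‑2‑methylpropene, C=C(C)CBr
Why: Lactone enolate alkylation; in the chair with CH2OTIPS and the C4 chain equatorial and the C3 methyl axial, axial attack occurs on the face anti to the axial methyl, giving the 3,5‑trans lactone.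

**Step 10**
Reactants: 10
Product: 11, acyclic C2–O–C9 ether diol (C10 primary OH, C3 tertiary OH; allyl on the C4 side, methallyl on C9)
Conditions: LiAlH4, THF, 0 °C
Reagents that add atoms: none
Why: Lactone reduction releases C10–OH for the diene and C3–OH for the later oxepane; no stereocentre is touched.

**Step 11**
Reactants: 11
Product: 12, (Z)‑oxonene (ring O, C2–C9; C6=C7 with Me on C7) bearing C9–CH2OH, C2–CH2OTIPS, C3(Me)OH, C4–OPMB
Conditions: Grubbs II (10 mol %), CH2Cl2 (2 mM), 40 °C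
Reagents that add atoms: none
Why: Ring‑closing metathesis; the gauche preference about the C2–O–C9 ether pre‑organises the diene, and the nine‑membered ring enforces the Z trisubstituted olefin.

**Step 12**
Reactants: 12
Product: 13, C6,C7‑cis‑diol of 12
Conditions: OsO4 (5 mol %), NMO, acetone/H2O, rt
Reagents that add atoms: osmium tetroxide, O=[Os](=O)(=O)=O (with NMO, C[N+]1([O-])CCOCC1, as terminal oxidant)
Why: Upjohn dihydroxylation removes the only olefin, so later hydroborations are chemoselective and C6/C7 are already at the oxidation level needed for the ketone/methylene.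

**Step 13**
Reactants: 13
Product: 14, C6,C7‑acetonide of 13 (C10–OH and C3–OH free)
Conditions: Me2C(OMe)2, PPTS, CH2Cl2, rt
Reagents that add atoms: 2,2‑dimethoxypropane, COC(C)(C)OC
Why: Only the cis‑1,2‑diol can form a five‑membered ketal.

**Step 14**
Reactants: 14
Product: 15, (E)‑enone: C9–CH=CH–C(=O)CH3
Conditions: DMP, NaHCO3, Ph3P=CHC(O)Me, CH2Cl2, 0→40 °C (one pot)
Reagents that add atoms: 1‑(triphenylphosphoranylidene)propan‑2‑one, CC(=O)C=P(c1ccccc1)(c1ccccc1)c1ccccc1
Why: Tandem Dess–Martin oxidation/Wittig olefination; the stabilised ylide traps the aldehyde before it can form a lactol with C3–OH, and gives the E‑enone.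

**Step 15**
Reactants: 15
Product: 16, (E)‑diene: C9–CH=CH–C(Me)=CH2
Conditions: Zn, CH2Br2, TiCl4, THF/CH2Cl2, 0 °C→rt
Reagents that add atoms: dibromomethane, BrCBr
Why: Lombardo methylenation is non‑basic, so the free tertiary alcohol cannot add as an alkoxide to the enone.

**Step 16**
Reactants: 16
Product: 17, primary alcohol at C1 (TIPS removed)
Conditions: TBAF, THF, 0 °C→rt
Reagents that add atoms: none
Why: Fluoride desilylation; PMB ether, acetonide and diene are inert.

**Step 17 (key step)**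
Reactants: 17
Product: 19, tricyclic Diels–Alder adduct (oxonane–tetrahydrofuran–cyclohexene with C11=C12(Me) and acetyl on C14), formed via triene 18 (C2–CH=CH–C(=O)CH3, not isolated)
Conditions: DMP, NaHCO3, Ph3P=CHC(O)Me, CH2Cl2, 0 °C→rt; then PhMe, 60 °C
Reagents that add atoms: 1‑(triphenylphosphoranylidene)propan‑2‑one, CC(=O)C=P(c1ccccc1)(c1ccccc1)c1ccccc1
Why: Oxidation/Wittig gives 18, which undergoes an exo intramolecular Diels–Alder reaction. The cis‑2,9‑disubstituted oxonane forces addition anti to C3/C8, giving the cis ring fusion (1R,10R), and the E‑enone gives trans H1/H14 (14R).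

**Step 18**
Reactants: 19
Product: 20, C14‑isopropenyl tricycle (C15=CH2)
Conditions: Zn, CH2Br2, TiCl4, THF/CH2Cl2, 0 °C→rt
Reagents that add atoms: dibromomethane, BrCBr
Why: Lombardo methylenation of the methyl ketone without epimerising the α‑centre C14.

**Step 19**
Reactants: 20
Product: 21, triol: C16 primary OH (15R), 11α‑OH (11S), 12R methyl, plus C3–OH
Conditions: 9‑BBN, THF, 0 °C→rt; then BH3·THF, 0 °C→rt; then NaOH, H2O2
Reagents that add atoms: hydrogen peroxide, OO
Why: Sequential hydroboration–oxidation. 9‑BBN adds to the isopropenyl group from the face anti to C1 in the A(1,3)‑minimised rotamer (15R). BH3 adds syn to C11=C12 from the convex face, anti to the pseudoaxial C10–C9 bond, giving the correct C12 and the C11 epimer.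

**Step 20**
Reactants: 21
Product: 22, tetracycle with the oxepane closed (C16–O–C3), 11α‑OH
Conditions: Tf2O (1.05 equiv), 2,6‑lutidine, CH2Cl2, −78→0 °C
Reagents that add atoms: none
Why: Selective triflation of the primary alcohol, then intramolecular Williamson displacement by the tertiary C3–OH forms the seven‑membered ether.

**Step 21**
Reactants: 22
Product: 23, C11 ketone
Conditions: DMP, NaHCO3, CH2Cl2, 0 °C
Reagents that add atoms: none
Why: Buffered Dess–Martin oxidation avoids enolisation, so the axial C12 methyl is not epimerised.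

**Step 22**
Reactants: 23
Product: 24, 11β‑alcohol (11R)
Conditions: NaBH4, CeCl3·7H2O, MeOH, −40 °C
Reagents that add atoms: none
Why: Luche reduction; the β‑face of the carbonyl is flanked by the axial C12 methyl and the C10–C9 bond, so hydride attacks from the α‑face and gives the equatorial alcohol cis to the methyl.

**Step 23**
Reactants: 24
Product: 25, 11‑acetate
Conditions: Ac2O, pyridine, DMAP, CH2Cl2, rt
Reagents that add atoms: acetic anhydride, CC(=O)OC(C)=O
Why: Standard acylation of the only free hydroxyl.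

**Step 24**
Reactants: 25
Product: 26, C4 alcohol (PMB removed)
Conditions: DDQ, CH2Cl2/pH 7 buffer, 0 °C
Reagents that add atoms: none
Why: Oxidative PMB cleavage; acetate, acetonide and ring ethers are inert and no olefin is present.

**Step 25**
Reactants: 26
Product: 27, C4 octanoate
Conditions: n‑C7H15COCl, pyridine, DMAP, CH2Cl2, 0→40 °C
Reagents that add atoms: octanoyl chloride, CCCCCCCC(=O)Cl
Why: Acylation of the hindered secondary alcohol before the base‑sensitive β‑acyloxy ketone exists.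

**Step 26**
Reactants: 27
Product: 28, C6,C7‑diol
Conditions: TFA/H2O (9:1), CH2Cl2, 0 °C
Reagents that add atoms: none
Why: Acetonide hydrolysis; both esters and the cyclic ethers survive brief aqueous acid.

**Step 27**
Reactants: 28
Product: 29, 7‑hydroxy‑6‑ketone
Conditions: DMP, NaHCO3, CH2Cl2, 0 °C→rt
Reagents that add atoms: none
Why: Only the secondary C6–OH can be oxidised; neutral conditions avoid β‑elimination of the octanoate.

**Step 28**
Reactants: 29
Product: 30, asbestinin 16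
Conditions: Burgess reagent, PhMe, 60 °C
Reagents that add atoms: none
Why: Burgess syn‑elimination of the tertiary α‑ketol; the freely rotating methyl hydrogens are more accessible than the ring C8–H, giving the exocyclic enone.

**Compound list**
1 | methyl (4S)-2,2-dimethyl-1,3-dioxolane-4-carboxylate | COC(=O)[C@@H]1COC(C)(C)O1 | starting material
2 | 1-[(4S)-2,2-dimethyl-1,3-dioxolan-4-yl]ethanone | CC(=O)[C@@H]1COC(C)(C)O1 | intermediate
3 | (2S)-2-[(4S)-2,2-dimethyl-1,3-dioxolan-4-yl]but-3-en-2-ol | C=C[C@](C)(O)[C@@H]1COC(C)(C)O1 | intermediate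
4 | (2S,3R)-2-[(4S)-2,2-dimethyl-1,3-dioxolan-4-yl]hex-5-ene-2,3-diol | C=CC[C@@H](O)[C@](C)(O)[C@@H]1COC(C)(C)O1 | intermediate
5 | C4‑O‑PMB ether of 4 | C=CC[C@@H](OCc1ccc(OC)cc1)[C@](C)(O)[C@@H]2COC(C)(C)O2 | intermediate
6 | (2S,3R,4R)-4-(PMB‑oxy)-3-methylhept-6-ene-1,2,3-triol | C=CC[C@@H](OCc1ccc(OC)cc1)[C@](C)(O)[C@@H](O)CO | intermediate
7 | 1‑O‑TIPS ether of 6 | C=CC[C@@H](OCc1ccc(OC)cc1)[C@](C)(O)[C@@H](O)CO[Si](C(C)C)(C(C)C)C(C)C | intermediate
8 | 2‑O‑carboxymethyl ether of 7 | C=CC[C@@H](OCc1ccc(OC)cc1)[C@](C)(O)[C@@H](OCC(=O)O)CO[Si](C(C)C)(C(C)C)C(C)C | intermediate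
9 | 1,4‑dioxan‑2‑one template | C=CC[C@@H](OCc1ccc(OC)cc1)[C@]2(C)OC(=O)CO[C@H]2CO[Si](C(C)C)(C(C)C)C(C)C | intermediate
10 | 3‑methallyl dioxanone (3,5‑trans) | C=CC[C@@H](OCc1ccc(OC)cc1)[C@]2(C)OC(=O)[C@H](CC(C)=C)O[C@H]2CO[Si](C(C)C)(C(C)C)C(C)C | intermediate
11 | acyclic ether diol (RCM precursor) | C=CC[C@@H](OCc1ccc(OC)cc1)[C@](C)(O)[C@H](CO[Si](C(C)C)(C(C)C)C(C)C)O[C@H](CO)CC(C)=C | intermediate
12 | (Z)‑oxonene | OC[C@@H]1C/C(C)=C\C[C@@H](OCc2ccc(OC)cc2)[C@](C)(O)[C@H](CO[Si](C(C)C)(C(C)C)C(C)C)O1 | intermediate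
13 | oxonane C6,C7‑cis‑diol | OC[C@@H]1CC(C)(O)C(O)C[C@@H](OCc2ccc(OC)cc2)[C@](C)(O)[C@H](CO[Si](C(C)C)(C(C)C)C(C)C)O1 | intermediate
14 | C6,C7‑acetonide | OC[C@@H]1CC2(C)OC(C)(C)OC2C[C@@H](OCc3ccc(OC)cc3)[C@](C)(O)[C@H](CO[Si](C(C)C)(C(C)C)C(C)C)O1 | intermediate
15 | C9 (E)‑enone | CC(=O)/C=C/[C@@H]1CC2(C)OC(C)(C)OC2C[C@@H](OCc3ccc(OC)cc3)[C@](C)(O)[C@H](CO[Si](C(C)C)(C(C)C)C(C)C)O1 | intermediate
16 | C9 (E)‑3‑methylbuta‑1,3‑dienyl oxonane | C=C(C)/C=C/[C@@H]1CC2(C)OC(C)(C)OC2C[C@@H](OCc3ccc(OC)cc3)[C@](C)(O)[C@H](CO[Si](C(C)C)(C(C)C)C(C)C)O1 | intermediate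
17 | C1 primary alcohol | C=C(C)/C=C/[C@@H]1CC2(C)OC(C)(C)OC2C[C@@H](OCc3ccc(OC)cc3)[C@](C)(O)[C@H](CO)O1 | intermediate
18 | diene–enone triene | C=C(C)/C=C/[C@@H]1CC2(C)OC(C)(C)OC2C[C@@H](OCc3ccc(OC)cc3)[C@](C)(O)[C@H](/C=C/C(C)=O)O1 | intermediate (not isolated)
19 | IMDA tricycle, C14 acetyl, C11=C12 | CC12C[C@@H]3O[C@@H]([C@H]4[C@@H](CC(C)=C[C@H]43)C(C)=O)[C@@](C)(O)[C@H](OCc5ccc(OC)cc5)CC1OC(C)(C)O2 | intermediate
20 | C14 isopropenyl tricycle | CC12C[C@@H]3O[C@@H]([C@H]4[C@@H](CC(C)=C[C@H]43)C(C)=C)[C@@](C)(O)[C@H](OCc5ccc(OC)cc5)CC1OC(C)(C)O2 | intermediate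
21 | C16/C11/C3 triol (11S,12R,15R) | CC12C[C@@H]3O[C@@H]([C@H]4[C@@H](C[C@@H](C)[C@H](O)[C@H]43)[C@@H](C)CO)[C@@](C)(O)[C@H](OCc5ccc(OC)cc5)CC1OC(C)(C)O2 | intermediate
22 | oxepane tetracycle, 11α‑OH | CC12C[C@@H]3O[C@H]4[C@H]5[C@@H](C[C@@H](C)[C@H](O)[C@H]53)[C@@H](C)CO[C@@]4(C)[C@H](OCc6ccc(OC)cc6)CC1OC(C)(C)O2 | intermediate
23 | C11 ketone | CC12C[C@@H]3O[C@H]4[C@H]5[C@@H](C[C@@H](C)C(=O)[C@H]53)[C@@H](C)CO[C@@]4(C)[C@H](OCc6ccc(OC)cc6)CC1OC(C)(C)O2 | intermediate
24 | 11β‑alcohol (11R) | CC12C[C@@H]3O[C@H]4[C@H]5[C@@H](C[C@@H](C)[C@@H](O)[C@H]53)[C@@H](C)CO[C@@]4(C)[C@H](OCc6ccc(OC)cc6)CC1OC(C)(C)O2 | intermediate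
25 | 11‑acetate | CC12C[C@@H]3O[C@H]4[C@H]5[C@@H](C[C@@H](C)[C@@H](OC(C)=O)[C@H]53)[C@@H](C)CO[C@@]4(C)[C@H](OCc6ccc(OC)cc6)CC1OC(C)(C)O2 | intermediate
26 | 11‑acetate, C4 alcohol | CC12C[C@@H]3O[C@H]4[C@H]5[C@@H](C[C@@H](C)[C@@H](OC(C)=O)[C@H]53)[C@@H](C)CO[C@@]4(C)[C@H](O)CC1OC(C)(C)O2 | intermediate
27 | 11‑acetate, 4‑octanoate, 6,7‑acetonide | CC12C[C@@H]3O[C@H]4[C@H]5[C@@H](C[C@@H](C)[C@@H](OC(C)=O)[C@H]53)[C@@H](C)CO[C@@]4(C)[C@H](OC(=O)CCCCCCC)CC1OC(C)(C)O2 | intermediate
28 | 6,7‑diol | CC1(O)C[C@@H]2O[C@H]3[C@H]4[C@@H](C[C@@H](C)[C@@H](OC(C)=O)[C@H]42)[C@@H](C)CO[C@@]3(C)[C@H](OC(=O)CCCCCCC)CC1O | intermediate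
29 | 7‑hydroxy‑6‑ketone | CC1(O)C[C@@H]2O[C@H]3[C@H]4[C@@H](C[C@@H](C)[C@@H](OC(C)=O)[C@H]42)[C@@H](C)CO[C@@]3(C)[C@H](OC(=O)CCCCCCC)CC1=O | intermediate
30 | asbestinin 16 | C=C1C[C@@H]2O[C@H]3[C@H]4[C@@H](C[C@@H](C)[C@@H](OC(C)=O)[C@H]42)[C@@H](C)CO[C@@]3(C)[C@H](OC(=O)CCCCCCC)CC1=O | target

**Totals**
Total steps: 28 (Steps 3, 14, 17 and 19 are one‑pot sequences counted once). Longest linear sequence: 28 (fully linear from 1).

**Three steps most likely to fail, with fallbacks**
- **Step 9 (dioxanone alkylation).** The kinetic 3,5‑trans selectivity and the stability of the hindered enolate are unproven on this substrate. Fallback: invert the template. Lactonize the glycolate onto O1 (from the C1/C2 diol, with C3/C4 held as a cyclic ketal); the required C9 epimer is then the diequatorial one and can be reached by base equilibration, i.e. thermodynamic rather than kinetic control.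
- **Step 19 (hydroboration).** C15 relies on acyclic A(1,3) control from C14 only, and the diastereomer ratio may be modest. Fallback: set C15 inside a ring. Use the ylide Ph3P=CHC(O)CH2OTBS in Step 17 so C16 is already oxygenated, methylenate C15, close the oxepane by allylic etherification with C3–OH, and hydrogenate the 15‑exo‑methylene from the face anti to C13.
- **Step 28 (Burgess dehydration).** Exo versus endo olefin selectivity and E1cB loss of the β‑octanoate are both risks. Fallback: dehydrate at the alcohol oxidation level. Silylate C6–OH of diol 28, eliminate the tertiary C7–OH to the 7(19)‑olefin (SOCl2/pyridine or Martin sulfurane), then desilylate and finish with a neutral allylic oxidation (DMP), so no enolisable β‑acyloxy ketone is present during the elimination.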